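The earlier runs and the new flask are calculated for an exercise; the scatter is artificial.

In mM per minute rather than percent of charge, the readings of product G (crystals J counted in) fall past their peak at nearly one pace in both runs, though the charges of substrate Z differ.

| flask | Z | X | remark | time |
|---|---|---|---|---|
| autumn | 0.25 M | 20 mM (held) | the very flask that is asked about, followed so far |  |
| dusk | 0.38 M | 20 mM (held) | run made earlier |  |
| flask | 0.25 M | 20 mM (held) |  | 2.0 h |

| run | time / min | G / % | J / % |
|---|---|---|---|
| autumn | 1.50 | 35.3 | 14.2 |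
| autumn | 2.50 | 46.4 | 27.3 |
| autumn | 4.00 | 54.3 | 41.2 |
| autumn | 6.00 | 58.4 | 51.2 |
| autumn | 10.0 | 59.2 | 57.1 |
| autumn | 15.0 | 58.1 | 55.8 |
| autumn | 20.0 | 55.0 | 54.3 |
| dusk | 4.00 | 54.4 | 42.0 |
| dusk | 6.00 | 59.1 | 53.2 |
| dusk | 8.00 | 60.6 | 57.2 |
| dusk | 15.0 | 60.2 | 59.4 |
| dusk | 20.0 | 58.9 | 57.9 |
| dusk | 30.0 | 55.4 | 55.3 |
| dusk | 50.0 | 50.0 | 48.8 |

(scatter of a reading: 0.3 percentage points)

- for G the J are counted in
- as a solid, counted per litre of solution: J
- at the start none of L is dissolved
- what may be going on: Z + L -> G; X <-> L; L + G -> Q; J <-> G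

* the G and J together standing at 2.0 h, as a percentage of the Z charged
* concentration of L in solution at 2.0 h, in percent of saturation

The dusk run loses 1.11 mM min⁻¹ between 15.0 min and 50.0 min, and the autumn run reads 1.05 mM min⁻¹ between 10.0 min and 20.0 min. The dusk figure is taken as the drain, D, the concentration of G lost per minute past the peak, a zero-order loss. Applied to the flask, which is the autumn run carried on, from 138 mM at 20.0 min, D removes 111 mM by 2.0 h, and this reckoning leaves 10.7% of the charge.

The forecast gives 11.5% (7% to 17%) for G and J together, a little above this reckoning, its ground being that “the loss is zero-order”, and it puts dissolved gas L at 99% of saturation (96% to 100%).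

The flask gives 10.5% for G and J together and 99.9% of saturation for L, both within the forecast's ranges. The cheap route to the first of these is D from two readings, multiplied by the time remaining and subtracted from the last reading.

    Z + L → G (k = 20.7 M⁻¹ min⁻¹)
    X ⇌ L, rate k2*(csat - [L]) (kL = 90.3 min⁻¹)
    L + G → Q (k = 19.3 M⁻¹ min⁻¹)
    J ⇌ G, rate k4*(cs4 - [G]) while solid is left; crystals form when [G] > cs4 (solubility = 4.60 mM, k = 0.667 min⁻¹)

A neighbouring flask charged with 0.62 M of Z takes the same reckoning. Lending it the dusk share of 60.2% at 15.0 min gives 373 mM, from which D removes 117 mM by 2.0 h, leaving 41.4% of its charge. That neighbour holds 43.3% of its charge as G and J together at 2.0 h.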